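**Retrosynthetic overview**
- The 6,7-dimethoxy pyranone ring is the only ring built, and it is closed last, by lactonisation (O1–C2) and dehydration (C3=C4) of a β-hydroxy ester.
- The key C3–C4 bond comes from an intermolecular aldol addition of the lithium enolate of ethyl (coumarin-7-yloxy)acetate to MOM-protected 2-hydroxy-4,5-dimethoxybenzaldehyde.
- The ester fragment comes from umbelliferone (its coumarin ring is bought intact) and ethyl bromoacetate by Williamson etherification.
- The aldehyde fragment comes from 2,4,5-trimethoxybenzaldehyde by chelation-controlled ortho-demethylation, then MOM protection.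
- Ring order: both benzene rings and the umbelliferone pyranone are purchased; the second pyranone ring forms in the final step.

Assumption: the target is achiral (no stereocentre in its SMILES), so there is no enantiomer to select; the two stereocentres that appear transiently in 8, 9 and 10 are uncontrolled and are erased in step 5.

**Route**

Step 1
Reactants: 1 2,4,5-trimethoxybenzaldehyde
Product: 2 2-hydroxy-4,5-dimethoxybenzaldehyde
Conditions: BCl3 (1.2 equiv, 1 M in CH2Cl2), CH2Cl2, -10 °C to rt, 3 h; aqueous work-up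
Reagents that add atoms: none
Why: Chelation-directed Lewis acid ether cleavage: BCl3 bound to the aldehyde oxygen delivers chloride only to the ortho methoxy group, so the 4- and 5-methoxy groups stay intact.

Step 2
Reactants: 2 2-hydroxy-4,5-dimethoxybenzaldehyde
Product: 3 4,5-dimethoxy-2-(methoxymethoxy)benzaldehyde
Conditions: MOMCl (1.5 equiv), iPr2NEt (2.0 equiv), CH2Cl2, 0 °C to rt, 12 h
Reagents that add atoms: chloromethyl methyl ether (MOMCl), COCCl
Why: SN2-type O-alkylation of the phenol gives a base-stable acetal, so the acidic OH cannot quench the enolate in step 4.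

Step 3
Reactants: 4 umbelliferone (7-hydroxy-2H-chromen-2-one); 5 ethyl bromoacetate
Product: 6 ethyl 2-[(2-oxo-2H-chromen-7-yl)oxy]acetate
Conditions: K2CO3 (1.5 equiv), acetone, reflux, 6 h
Reagents that add atoms: none
Why: Williamson ether synthesis of an acidic phenol with a reactive α-halo ester; the lactone is untouched by anhydrous K2CO3.

Step 4
Reactants: 6 ethyl 2-[(2-oxo-2H-chromen-7-yl)oxy]acetate; 3 4,5-dimethoxy-2-(methoxymethoxy)benzaldehyde
Product: 8 ethyl 3-[4,5-dimethoxy-2-(methoxymethoxy)phenyl]-3-hydroxy-2-[(2-oxo-2H-chromen-7-yl)oxy]propanoate (racemic syn/anti mixture), via lithium enolate 7 (not isolated)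
Conditions: 6 (1.15 equiv) added to LiN(SiMe3)2 (1.2 equiv), THF, -78 °C, 20 min; then 3 (1.0 equiv) in THF, -78 °C, 1.5 h; AcOH quench at -78 °C
Reagents that add atoms: none
Why: Intermolecular aldol addition of a preformed kinetic lithium ester enolate to a non-enolisable aldehyde at -78 °C, which outruns attack on the coumarin lactone; the two new stereocentres form as an uncontrolled racemic syn/anti mixture that is erased in step 5.

Step 5
Reactants: 8 ethyl 3-[4,5-dimethoxy-2-(methoxymethoxy)phenyl]-3-hydroxy-2-[(2-oxo-2H-chromen-7-yl)oxy]propanoate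
Product: 11 daphnoretin methyl ether (6,7-dimethoxy-3-[(2-oxo-2H-chromen-7-yl)oxy]-2H-chromen-2-one), via free phenol hydroxy ester 9 (not isolated), via 4-hydroxy-3,4-dihydrocoumarin 10 (not isolated)
Conditions: HCl (3 M aq., 5 equiv), EtOH, 45 °C, 2 h; evaporate; then p-TsOH·H2O (0.2 equiv), toluene, reflux, Dean–Stark, 4 h
Reagents that add atoms: none
Why: Acetal hydrolysis frees the phenol, six-membered lactonisation onto the ethyl ester and acid-catalysed benzylic dehydration then give the conjugated coumarin, and any open-chain acrylate from early dehydration is re-protonated at the electron-rich benzylic carbon and funnelled to the same lactone.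

**Compound list**
1 | 2,4,5-trimethoxybenzaldehyde | COc1cc(OC)c(C=O)cc1OC | starting material
2 | 2-hydroxy-4,5-dimethoxybenzaldehyde | COc1cc(O)c(C=O)cc1OC | intermediate
3 | 4,5-dimethoxy-2-(methoxymethoxy)benzaldehyde | COCOc1cc(OC)c(OC)cc1C=O | intermediate
4 | umbelliferone (7-hydroxy-2H-chromen-2-one) | O=c1ccc2ccc(O)cc2o1 | starting material
5 | ethyl bromoacetate | CCOC(=O)CBr | starting material
6 | ethyl 2-[(2-oxo-2H-chromen-7-yl)oxy]acetate | CCOC(=O)COc1ccc2ccc(=O)oc2c1 | intermediate
7 | lithium enolate of 6 (lithium 1-ethoxy-2-[(2-oxo-2H-chromen-7-yl)oxy]ethen-1-olate, geometry not controlled) | [Li+].CCOC([O-])=COc1ccc2ccc(=O)oc2c1 | intermediate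
8 | ethyl 3-[4,5-dimethoxy-2-(methoxymethoxy)phenyl]-3-hydroxy-2-[(2-oxo-2H-chromen-7-yl)oxy]propanoate (racemic, syn/anti mixture) | CCOC(=O)C(Oc1ccc2ccc(=O)oc2c1)C(O)c1cc(OC)c(OC)cc1OCOC | intermediate
9 | ethyl 3-hydroxy-3-(2-hydroxy-4,5-dimethoxyphenyl)-2-[(2-oxo-2H-chromen-7-yl)oxy]propanoate (racemic, syn/anti mixture) | CCOC(=O)C(Oc1ccc2ccc(=O)oc2c1)C(O)c1cc(OC)c(OC)cc1O | intermediate
10 | 4-hydroxy-6,7-dimethoxy-3-[(2-oxo-2H-chromen-7-yl)oxy]-3,4-dihydro-2H-chromen-2-one (racemic, cis/trans mixture) | COc1cc2c(cc1OC)OC(=O)C(Oc1ccc3ccc(=O)oc3c1)C2O | intermediate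
11 | daphnoretin methyl ether (6,7-dimethoxy-3-[(2-oxo-2H-chromen-7-yl)oxy]-2H-chromen-2-one; achiral) | COc1cc2cc(Oc3ccc4ccc(=O)oc4c3)c(=O)oc2cc1OC | target

**Totals**
Total step count: 5.
Longest linear sequence: 4 steps (steps 1, 2, 4, 5); the ester arm is 3 steps (steps 3, 4, 5).

**Three steps most likely to fail, with fallbacks**

Step 4 (aldol). The enolate 7 carries an electrophilic coumarin lactone and may self-condense before the aldehyde is added. The fallback sets out from 6 and comes back to the route at 11. Saponify 6 (LiOH, THF/H2O, then HCl to pH 1, which recloses any opened lactone) to 2-[(2-oxo-2H-chromen-7-yl)oxy]acetic acid F1. Heat F1 with the unprotected aldehyde 2 in Ac2O/Et3N at 120 °C (Perkin–Oglialoro condensation). The mixed anhydride acetic 2-[(2-oxo-2H-chromen-7-yl)oxy]acetic anhydride F2 forms in the flask, is enolised by the amine, condenses with the aldehyde carbon and lactonises onto the phenol, giving 11 directly without any strongly basic enolate.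

Step 5 (deprotection, lactonisation, dehydration). The very electron-rich benzylic alcohol may dehydrate before the lactone closes and leave an open acrylate of the wrong geometry. The fallback sets out from 8 and comes back to the route at 11; it dehydrates on purpose first and closes the ring thermally.
- Acetylate 8 (Ac2O, Et3N, DMAP, CH2Cl2) to ethyl 3-acetoxy-3-[4,5-dimethoxy-2-(methoxymethoxy)phenyl]-2-[(2-oxo-2H-chromen-7-yl)oxy]propanoate F3.
- Add DBU to eliminate to ethyl 3-[4,5-dimethoxy-2-(methoxymethoxy)phenyl]-2-[(2-oxo-2H-chromen-7-yl)oxy]prop-2-enoate F4 (E/Z mixture).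
- Cleave the MOM group (HCl, EtOH, 40 °C) to ethyl 3-(2-hydroxy-4,5-dimethoxyphenyl)-2-[(2-oxo-2H-chromen-7-yl)oxy]prop-2-enoate F5.
- Heat F5 in N,N-diethylaniline at 210 °C, where thermal E/Z isomerisation feeds irreversible lactonisation to 11.

Step 2 (MOM protection). The phenol is hydrogen-bonded to the aldehyde and can react sluggishly, and the MOM group forces an acidic unmasking later. The fallback sets out from 2 and comes back to the route at 9; it uses a protecting group that is removed under neutral conditions. Alkylate 2 with allyl bromide (K2CO3, DMF, rt) to 4,5-dimethoxy-2-(prop-2-en-1-yloxy)benzaldehyde F6. Add enolate 7 under the step 4 conditions to give ethyl 3-[4,5-dimethoxy-2-(prop-2-en-1-yloxy)phenyl]-3-hydroxy-2-[(2-oxo-2H-chromen-7-yl)oxy]propanoate F7. Remove the allyl group with Pd(PPh3)4 (zerovalent palladium, 3 mol %) and morpholine in THF at rt to give the free phenol 9, which then continues through the second stage of step 5.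

**Further compounds**
F1 | step 4 | 2-[(2-oxo-2H-chromen-7-yl)oxy]acetic acid | OC(=O)COc1ccc2ccc(=O)oc2c1
F2 | step 4 | acetic 2-[(2-oxo-2H-chromen-7-yl)oxy]acetic anhydride | CC(=O)OC(=O)COc1ccc2ccc(=O)oc2c1
F3 | step 5 | ethyl 3-acetoxy-3-[4,5-dimethoxy-2-(methoxymethoxy)phenyl]-2-[(2-oxo-2H-chromen-7-yl)oxy]propanoate (diastereomer mixture) | CCOC(=O)C(Oc1ccc2ccc(=O)oc2c1)C(OC(C)=O)c1cc(OC)c(OC)cc1OCOC
F4 | step 5 | ethyl 3-[4,5-dimethoxy-2-(methoxymethoxy)phenyl]-2-[(2-oxo-2H-chromen-7-yl)oxy]prop-2-enoate (E/Z mixture) | CCOC(=O)C(Oc1ccc2ccc(=O)oc2c1)=Cc1cc(OC)c(OC)cc1OCOC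
F5 | step 5 | ethyl 3-(2-hydroxy-4,5-dimethoxyphenyl)-2-[(2-oxo-2H-chromen-7-yl)oxy]prop-2-enoate (E/Z mixture) | CCOC(=O)C(Oc1ccc2ccc(=O)oc2c1)=Cc1cc(OC)c(OC)cc1O
F6 | step 2 | 4,5-dimethoxy-2-(prop-2-en-1-yloxy)benzaldehyde | C=CCOc1cc(OC)c(OC)cc1C=O
F7 | step 2 | ethyl 3-[4,5-dimethoxy-2-(prop-2-en-1-yloxy)phenyl]-3-hydroxy-2-[(2-oxo-2H-chromen-7-yl)oxy]propanoate (diastereomer mixture) | CCOC(=O)C(Oc1ccc2ccc(=O)oc2c1)C(O)c1cc(OC)c(OC)cc1OCC=C
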